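**Strategy**

Everything rests on disconnecting the bond between C3 of the 2,3-dihydro-1,4-benzodioxine ring and the ipso carbon of the 3,4,5-trimethoxyphenyl ring. Because C3 carries ring oxygen O4, a carboxyl group there is a traceless handle: Ir/Ni decarboxylative arylation of a benzodioxine-carboxylic acid with 5-bromo-1,2,3-trimethoxybenzene joins the fragments through an α-aryloxy radical and sets the aryl-bearing centre trans to the C2 substituent, whose configuration derives from (S)-glycidyl trityl ether. The precursor is a cis acid with a formyl group in place of the enal; its carboxyl-bearing stereocentre is erased in the radical, so only C2 has to be built, by Mitsunobu etherification and 6-exo epoxide opening.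

Key step: step 6

Remark: compounds 1, 4, 9 and 11 are taken as commercially available. The epoxide-carbon configuration of 3 is carried as a single isomer only for clean intermediates, since that centre is planarised in step 6. CIP descriptors change along the route with substituent priorities, so the SMILES are authoritative.

**Route**

Step 1
Reactants: 1 (S)-glycidyl trityl ether
Product: 2 (2S)-1-(trityloxy)but-3-en-2-ol
Conditions: Me3S+ I− (3 equiv), n-BuLi (3 equiv), THF, −10 °C to rt
Reagents that add atoms: trimethylsulfonium iodide, C[S+](C)C.[I-]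
Why: Dimethylsulfonium methylide (Corey–Chaykovsky reagent) opens the epoxide at its CH2 terminus and the β-sulfonium alkoxide then loses dimethyl sulfide, a one-carbon epoxide-to-allylic-alcohol homologation that leaves the C–O stereocentre untouched.

Step 2
Reactants: 2 (2S)-1-(trityloxy)but-3-en-2-ol
Product: 3 (2R,3S)-3,4-epoxy-1-(trityloxy)butan-2-ol (erythro)
Conditions: Ti(OiPr)4 (0.3 equiv), D-(−)-diisopropyl tartrate (0.36 equiv), t-BuOOH, 4 Å MS, CH2Cl2, −20 °C
Reagents that add atoms: tert-butyl hydroperoxide, CC(C)(C)OO
Why: Sharpless asymmetric epoxidation in its matched sense (this enantiomer of the secondary allylic alcohol is the fast-reacting one with the D-tartrate) should deliver oxygen to one alkene face and set the epoxide carbon erythro to the carbinol under reagent control reinforced by the substrate.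

Step 3
Reactants: 3 (2R,3S)-3,4-epoxy-1-(trityloxy)butan-2-ol; 4 3,4,5-trihydroxybenzaldehyde
Product: 5 3,5-dihydroxy-4-{(1S)-1-[(2S)-oxiran-2-yl]-2-(trityloxy)ethoxy}benzaldehyde
Conditions: PPh3, DIAD, THF, 0 °C to rt (4 in slight excess)
Reagents that add atoms: none
Why: Mitsunobu etherification, in which the 4-OH (para to the formyl group and the most acidic phenol) should displace the activated secondary alcohol by SN2 with inversion, setting the configuration of the future C2 of the benzodioxine while epoxide and aldehyde stay inert under the neutral conditions.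

Step 4
Reactants: 5 3,5-dihydroxy-4-{(1S)-1-[(2S)-oxiran-2-yl]-2-(trityloxy)ethoxy}benzaldehyde
Product: 7 (2S,3R)-3-(hydroxymethyl)-8-(methoxymethoxy)-2-[(trityloxy)methyl]-2,3-dihydro-1,4-benzodioxine-6-carbaldehyde, via cyclised phenol 6 (not isolated)
Conditions: K2CO3, DMF, 60 °C; then MOMCl, 0 °C to rt
Reagents that add atoms: chloromethyl methyl ether, COCCl
Why: Intramolecular phenoxide opening of the epoxide in the 6-exo-tet mode (the two ortho phenols are equivalent) attacks the internal epoxide carbon with inversion to close the dioxane ring as the cis isomer and free the primary alcohol, after which the remaining phenoxide is capped chemoselectively by Williamson etherification as its MOM ether.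

Step 5
Reactants: 7 (2S,3R)-3-(hydroxymethyl)-8-(methoxymethoxy)-2-[(trityloxy)methyl]-2,3-dihydro-1,4-benzodioxine-6-carbaldehyde
Product: 8 (2S,3S)-7-formyl-5-(methoxymethoxy)-3-[(trityloxy)methyl]-2,3-dihydro-1,4-benzodioxine-2-carboxylic acid (cis)
Conditions: TEMPO (cat.), PhI(OAc)2, MeCN/H2O (1:1), rt
Reagents that add atoms: water, O
Why: Oxoammonium (TEMPO/PhI(OAc)2) oxidation takes the primary alcohol through the aldehyde hydrate to the carboxylic acid under near-neutral conditions that should spare the aryl aldehyde and the trityl and MOM ethers.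

Step 6
Reactants: 8 (2S,3S)-7-formyl-5-(methoxymethoxy)-3-[(trityloxy)methyl]-2,3-dihydro-1,4-benzodioxine-2-carboxylic acid; 9 5-bromo-1,2,3-trimethoxybenzene
Product: 10 (2S,3S)-8-(methoxymethoxy)-3-(3,4,5-trimethoxyphenyl)-2-[(trityloxy)methyl]-2,3-dihydro-1,4-benzodioxine-6-carbaldehyde (trans)
Conditions: Ir[dF(CF3)ppy]2(dtbbpy)PF6 (1 mol%), NiCl2·glyme (10 mol%), dtbbpy (15 mol%), Cs2CO3, DMF, blue LEDs, rt, degassed (9 in excess)
Reagents that add atoms: none
Why: Metallaphotoredox decarboxylative arylation: the excited Ir(III) complex oxidises the caesium carboxylate of 8, CO2 is lost, and the resulting α-aryloxy radical at the ring carbon bonded to O1 is trapped by nickel that has oxidatively added bromide 9, after which reductive elimination from Ni(III) forms the aryl–C(sp3) bond and the reduced iridium closes the nickel cycle. The closest known reaction type is the Ir/Ni dual-catalytic decarboxylative cross-coupling of α-oxy and α-amino carboxylic acids with aryl halides, for which cyclic α-aryloxy acids are established radical precursors. No ring is closed in this step. The one new stereocentre, the aryl-bearing ring carbon, is set under substrate control by the neighbouring stereocentre: the planarised radical carries the bulky trityloxymethyl group on the adjacent carbon, so nickel capture and C–C bond formation should take place on the opposite face and give the trans-2,3-disubstituted ring whichever configuration the acid carbon had. The step needs trans diastereoselectivity and cross-coupling in preference to protodecarboxylation or O-arylation of the carboxylate; the former is secured by the adjacent substituent together with reversible radical capture at nickel, the latter by the low oxidation potential of the α-oxy carboxylate and by a bromide whose two meta methoxy groups offset the para one. The aryl aldehyde and the MOM and trityl ethers should be inert to visible light and carbonate base.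

Step 7
Reactants: 10 (2S,3S)-8-(methoxymethoxy)-3-(3,4,5-trimethoxyphenyl)-2-[(trityloxy)methyl]-2,3-dihydro-1,4-benzodioxine-6-carbaldehyde; 11 (1,3-dioxolan-2-ylmethyl)triphenylphosphonium bromide
Product: 13 (2E)-3-[(2S,3S)-8-hydroxy-2-(hydroxymethyl)-3-(3,4,5-trimethoxyphenyl)-2,3-dihydro-1,4-benzodioxin-6-yl]prop-2-enal, via vinyl dioxolane 12 (not isolated)
Conditions: t-BuOK, THF, 0 °C to rt; then 3 M aq. HCl, THF, 40 °C
Reagents that add atoms: water, O
Why: Wittig olefination with the acetal-bearing ylide gives the two-carbon-homologated vinyl dioxolane as an E/Z mixture, and aqueous acid should then hydrolyse the acetal to the enal with equilibration to the conjugated E isomer while also cleaving the trityl ether and the phenolic MOM acetal, no stereocentre being touched.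

**Compound list**

1 | (S)-glycidyl trityl ether [(2S)-2-(trityloxymethyl)oxirane] | C1O[C@@H]1COC(c2ccccc2)(c3ccccc3)c4ccccc4 | starting material
2 | (2S)-1-(trityloxy)but-3-en-2-ol | O[C@@H](C=C)COC(c1ccccc1)(c2ccccc2)c3ccccc3 | intermediate
3 | (2R,3S)-3,4-epoxy-1-(trityloxy)butan-2-ol, erythro | O[C@@H]([C@@H]1CO1)COC(c2ccccc2)(c3ccccc3)c4ccccc4 | intermediate
4 | 3,4,5-trihydroxybenzaldehyde | O=Cc1cc(O)c(O)c(O)c1 | starting material
5 | 3,5-dihydroxy-4-{(1S)-1-[(2S)-oxiran-2-yl]-2-(trityloxy)ethoxy}benzaldehyde | O=Cc1cc(O)c(O[C@H]([C@@H]2CO2)COC(c3ccccc3)(c4ccccc4)c5ccccc5)c(O)c1 | intermediate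
6 | (2S,3R)-8-hydroxy-3-(hydroxymethyl)-2-[(trityloxy)methyl]-2,3-dihydro-1,4-benzodioxine-6-carbaldehyde, cis | O=Cc1cc(O)c2c(c1)O[C@H](CO)[C@H](COC(c3ccccc3)(c4ccccc4)c5ccccc5)O2 | intermediate
7 | (2S,3R)-3-(hydroxymethyl)-8-(methoxymethoxy)-2-[(trityloxy)methyl]-2,3-dihydro-1,4-benzodioxine-6-carbaldehyde, cis | O=Cc1cc(OCOC)c2c(c1)O[C@H](CO)[C@H](COC(c3ccccc3)(c4ccccc4)c5ccccc5)O2 | intermediate
8 | (2S,3S)-7-formyl-5-(methoxymethoxy)-3-[(trityloxy)methyl]-2,3-dihydro-1,4-benzodioxine-2-carboxylic acid, cis | O=Cc1cc(OCOC)c2c(c1)O[C@H](C(=O)O)[C@H](COC(c3ccccc3)(c4ccccc4)c5ccccc5)O2 | intermediate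
9 | 5-bromo-1,2,3-trimethoxybenzene | COc1cc(Br)cc(OC)c1OC | starting material
10 | (2S,3S)-8-(methoxymethoxy)-3-(3,4,5-trimethoxyphenyl)-2-[(trityloxy)methyl]-2,3-dihydro-1,4-benzodioxine-6-carbaldehyde, trans | COc1cc([C@@H]2Oc3cc(C=O)cc(OCOC)c3O[C@H]2COC(c4ccccc4)(c5ccccc5)c6ccccc6)cc(OC)c1OC | intermediate
11 | (1,3-dioxolan-2-ylmethyl)triphenylphosphonium bromide | [Br-].C1COC(C[P+](c2ccccc2)(c3ccccc3)c4ccccc4)O1 | starting material
12 | 2-{2-[(2S,3S)-8-(methoxymethoxy)-3-(3,4,5-trimethoxyphenyl)-2-[(trityloxy)methyl]-2,3-dihydro-1,4-benzodioxin-6-yl]ethenyl}-1,3-dioxolane, E/Z mixture (alkene geometry left open) | COc1cc([C@@H]2Oc3cc(C=CC4OCCO4)cc(OCOC)c3O[C@H]2COC(c5ccccc5)(c6ccccc6)c7ccccc7)cc(OC)c1OC | intermediate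
13 | (2E)-3-[(2S,3S)-8-hydroxy-2-(hydroxymethyl)-3-(3,4,5-trimethoxyphenyl)-2,3-dihydro-1,4-benzodioxin-6-yl]prop-2-enal | COc1cc([C@@H]2Oc3cc(/C=C/C=O)cc(O)c3O[C@H]2CO)cc(OC)c1OC | target

**Step count and risks**

Total step count: 7. Longest linear sequence: 7 steps (1 to 13); 4, 9 and 11 enter at steps 3, 6 and 7.

Steps most likely to fail:

Step 6. Nickel may capture the α-aryloxy radical with too little facial discrimination, or protodecarboxylation may outrun oxidative addition of the bromide. The fallback sets out from 8 and comes back at 10. Esterification of 8 with N-hydroxyphthalimide (DIC, CH2Cl2, rt) would give 1,3-dioxoisoindolin-2-yl (2S,3S)-7-formyl-5-(methoxymethoxy)-3-[(trityloxy)methyl]-2,3-dihydro-1,4-benzodioxine-2-carboxylate F1. This redox-active ester would then be joined to 5-iodo-1,2,3-trimethoxybenzene by nickel-catalysed reductive cross-electrophile coupling (NiBr2·glyme, dtbbpy, Zn, DMA, rt). The radical is now formed by single-electron reduction, without light or base, next to the aryl–nickel species, and the same substrate control should again favour trans-10.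

Step 3. The two phenols flanking the 4-OH may protonate or chelate the phosphonium betaine, eroding site selectivity and slowing displacement at the hindered carbinol. The fallback sets out from 4 and comes back at 5. Peracetylation (Ac2O, pyridine) would give 3,4,5-triacetoxybenzaldehyde F2. Aminolysis with one equivalent of morpholine should remove the para acetate, the most activated one, to leave 3,5-diacetoxy-4-hydroxybenzaldehyde F3 with a single free phenol. Mitsunobu etherification of F3 with 3 (PPh3, DIAD, THF) would give 3,5-diacetoxy-4-{(1S)-1-[(2S)-oxiran-2-yl]-2-(trityloxy)ethoxy}benzaldehyde F4, and cold methanolysis (K2CO3, MeOH, 0 °C) would return 5.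

Step 7. Acid strong enough to cleave the phenolic MOM acetal may also act on the freshly unmasked enal (conjugate addition, oligomerisation), or the unmasking may stop at partly protected stages. The fallback sets out from 10 and comes back at 13. Trityl and MOM would be removed first (3 M aq. HCl, THF, 40 °C) to give (2S,3S)-8-hydroxy-2-(hydroxymethyl)-3-(3,4,5-trimethoxyphenyl)-2,3-dihydro-1,4-benzodioxine-6-carbaldehyde F5. Wittig olefination of F5 with the stabilised ylide (triphenylphosphoranylidene)acetaldehyde (toluene, 80 °C) tolerates the free hydroxyl groups and should give the E-enal 13 directly, with no acid after the enal is formed.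

Further compounds
F1 | step 6 | 1,3-dioxoisoindolin-2-yl (2S,3S)-7-formyl-5-(methoxymethoxy)-3-[(trityloxy)methyl]-2,3-dihydro-1,4-benzodioxine-2-carboxylate | O=Cc1cc(OCOC)c2c(c1)O[C@H](C(=O)ON3C(=O)c4ccccc4C3=O)[C@H](COC(c5ccccc5)(c6ccccc6)c7ccccc7)O2
F2 | step 3 | 3,4,5-triacetoxybenzaldehyde | CC(=O)Oc1cc(C=O)cc(OC(C)=O)c1OC(C)=O
F3 | step 3 | 3,5-diacetoxy-4-hydroxybenzaldehyde | CC(=O)Oc1cc(C=O)cc(OC(C)=O)c1O
F4 | step 3 | 3,5-diacetoxy-4-{(1S)-1-[(2S)-oxiran-2-yl]-2-(trityloxy)ethoxy}benzaldehyde | CC(=O)Oc1cc(C=O)cc(OC(C)=O)c1O[C@H]([C@@H]2CO2)COC(c3ccccc3)(c4ccccc4)c5ccccc5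
F5 | step 7 | (2S,3S)-8-hydroxy-2-(hydroxymethyl)-3-(3,4,5-trimethoxyphenyl)-2,3-dihydro-1,4-benzodioxine-6-carbaldehyde | COc1cc([C@@H]2Oc3cc(C=O)cc(O)c3O[C@H]2CO)cc(OC)c1OC
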